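The route rests on disconnecting the tetrasubstituted C3=C4 double bond of the pyranone ring (ring B), which carries a methyl group at each end and lies between the lactone carbonyl C2 and C4a of the benzene ring (ring A). A single intramolecular Wittig olefination forms this bond and closes ring B. The precursor is the 2-(triphenylphosphoranylidene)propanoate ester of 4'-benzyloxy-2'-hydroxy-6'-methoxyacetophenone, whose acetyl group supplies C4 and its methyl. The coumarin is then formylated at C8, prenylated at C6 by Claisen rearrangement and joined by Nozaki–Hiyama–Kishi coupling to a cyclohexenyl triflate (ring C), whose three stereocentres stem from one dianionic Ireland–Claisen rearrangement.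

Key step: step 4

Assumption: the carbinol carbon created in step 19 is carried forward as a mixture of epimers, because step 20 converts it into the ketone carbon.

Step 1
Reactants: 1 2',4'-dihydroxy-6'-methoxyacetophenone; 2 benzyl bromide
Product: 3 4'-(benzyloxy)-2'-hydroxy-6'-methoxyacetophenone
Conditions: K2CO3 (1.1 equiv), acetone, 56 °C
Reagents that add atoms: none
Why: Williamson ether synthesis in which the 4'-hydroxyl, para to the acetyl group and not hydrogen-bonded, is alkylated while the 2'-hydroxyl stays locked in its chelate with the ketone.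

Step 2
Reactants: 3 4'-(benzyloxy)-2'-hydroxy-6'-methoxyacetophenone; 4 2-bromopropanoyl bromide (racemic)
Product: 5 2-acetyl-5-(benzyloxy)-3-methoxyphenyl 2-bromopropanoate (racemic)
Conditions: pyridine, DMAP (cat.), CH2Cl2, 0 °C
Reagents that add atoms: none
Why: O-acylation of the remaining phenol by the acyl bromide under an amine base that is too weak to enolise the ketone toward a Baker–Venkataraman acyl shift.

Step 3
Reactants: 5 2-acetyl-5-(benzyloxy)-3-methoxyphenyl 2-bromopropanoate; 6 triphenylphosphine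
Product: 8 2-acetyl-5-(benzyloxy)-3-methoxyphenyl 2-(triphenylphosphoranylidene)propanoate, via phosphonium bromide 7 (not isolated)
Conditions: MeCN, 60 °C; then Et3N, 0 → 23 °C; aqueous wash
Reagents that add atoms: none
Why: SN2 quaternisation of the activated secondary α-bromo ester followed by removal of the ester- and phosphonium-acidified α-proton by triethylamine is the standard preparation of a stabilised Wittig ylide, and the α-stereocentre disappears.

Step 4
Reactants: 8 2-acetyl-5-(benzyloxy)-3-methoxyphenyl 2-(triphenylphosphoranylidene)propanoate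
Product: 9 7-(benzyloxy)-5-methoxy-3,4-dimethylchromen-2-one
Conditions: PhMe, 110 °C
Reagents that add atoms: none
Why: The nucleophilic ylide carbon (future C3) adds to the neighbouring acetyl carbonyl carbon (future C4) to give an oxaphosphetane, which undergoes cycloreversion to the C3=C4 double bond and triphenylphosphine oxide (intramolecular Wittig reaction). The closest known reaction type is the coumarin synthesis from ortho-acylaryl (triphenylphosphoranylidene)acetates; the α-methyl ylide and the ketone acceptor should make this case slower, hence the reflux temperature. Ring B is closed in a 6-exo-trig mode, the attacked C=O bond lying outside the ring being formed. No stereocentre is created and the six-membered ring allows only the cis, endocyclic alkene. The step needs chemoselectivity for olefination over acyl transfer: only the ortho acetyl carbonyl is within reach of the ylide carbon, the ylide has no α-hydrogen from which a ketene could form, and the amine base is washed out before heating so that no ketone enolate can attack the aryl ester. The strong P=O bond and the conjugated pyranone that results should drive the closure despite the low reactivity of ester ylides toward ketones.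

Step 5
Reactants: 9 7-(benzyloxy)-5-methoxy-3,4-dimethylchromen-2-one
Product: 10 7-hydroxy-5-methoxy-3,4-dimethylchromen-2-one
Conditions: H2 (1 atm), Pd/C (10 wt %), EtOAc–MeOH, 23 °C
Reagents that add atoms: none
Why: Hydrogenolysis of the benzyl ether on palladium frees the 7-hydroxyl, the tetrasubstituted conjugated C3=C4 bond being inert under these conditions.

Step 6
Reactants: 10 7-hydroxy-5-methoxy-3,4-dimethylchromen-2-one; 11 hexamethylenetetramine
Product: 12 7-hydroxy-5-methoxy-3,4-dimethyl-2-oxo-2H-chromene-8-carbaldehyde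
Conditions: CF3CO2H, 90 °C; then H2O, 60 °C
Reagents that add atoms: water, O
Why: Duff formylation ortho to the 7-hydroxyl (aminomethylation by the iminium ion, hydride transfer, hydrolysis) should go to C8, the position preferred in 7-hydroxycoumarins and activated by O1, O7 and the para methoxy group, while C6 is shielded by the 5-methoxy group that the C4 methyl pushes toward it.

Step 7
Reactants: 12 7-hydroxy-5-methoxy-3,4-dimethyl-2-oxo-2H-chromene-8-carbaldehyde; 13 3-chloro-3-methylbut-1-yne
Product: 14 5-methoxy-3,4-dimethyl-7-[(2-methylbut-3-yn-2-yl)oxy]-2-oxo-2H-chromene-8-carbaldehyde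
Conditions: DBU, CuCl2 (1 mol %), MeCN, 0 → 23 °C
Reagents that add atoms: none
Why: Copper-catalysed O-propargylation of the phenoxide by the tertiary propargylic chloride (through a copper-stabilised propargylic cation) is the usual entry to aryl 1,1-dimethylpropargyl ethers and tolerates the hydrogen-bonded ortho-formyl phenol.

Step 8
Reactants: 14 5-methoxy-3,4-dimethyl-7-[(2-methylbut-3-yn-2-yl)oxy]-2-oxo-2H-chromene-8-carbaldehyde
Product: 15 5-methoxy-3,4-dimethyl-7-[(2-methylbut-3-en-2-yl)oxy]-2-oxo-2H-chromene-8-carbaldehyde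
Conditions: H2 (1 atm), Pd/CaCO3 poisoned with Pb(OAc)2 (Lindlar catalyst), quinoline, EtOAc, 23 °C
Reagents that add atoms: none
Why: Lindlar semihydrogenation adds one equivalent of hydrogen to the terminal alkyne and leaves the aldehyde, the lactone and the C3=C4 bond untouched.

Step 9
Reactants: 15 5-methoxy-3,4-dimethyl-7-[(2-methylbut-3-en-2-yl)oxy]-2-oxo-2H-chromene-8-carbaldehyde
Product: 16 7-hydroxy-5-methoxy-3,4-dimethyl-6-(3-methylbut-2-en-1-yl)-2-oxo-2H-chromene-8-carbaldehyde
Conditions: PhNEt2, 130 °C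
Reagents that add atoms: none
Why: Aromatic Claisen rearrangement ([3,3] shift) of the 1,1-dimethylallyl ether can only reach C6 because C8 carries the formyl group, so the allyl unit arrives inverted as a 3-methylbut-2-enyl group and tautomerisation restores the phenol.

Step 10
Reactants: 16 7-hydroxy-5-methoxy-3,4-dimethyl-6-(3-methylbut-2-en-1-yl)-2-oxo-2H-chromene-8-carbaldehyde
Product: 17 7-[(tert-butyldimethylsilyl)oxy]-5-methoxy-3,4-dimethyl-6-(3-methylbut-2-en-1-yl)-2-oxo-2H-chromene-8-carbaldehyde
Conditions: TBSOTf, 2,6-lutidine, CH2Cl2, 0 °C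
Reagents that add atoms: tert-butyldimethylsilyl trifluoromethanesulfonate, CC(C)(C)[Si](C)(C)OS(=O)(=O)C(F)(F)F
Why: Silyl ether formation with the reactive silyl triflate protects the hindered, hydrogen-bonded phenol for the organometallic coupling.

Step 11
Reactants: 18 ethyl (3S)-3-hydroxybutanoate; 19 (Z)-but-2-en-1-ol
Product: 20 (Z)-but-2-en-1-yl (3S)-3-hydroxybutanoate
Conditions: Ti(OEt)4 (10 mol %), 19 (4 equiv), 100 °C, ethanol distilled off
Reagents that add atoms: none
Why: Titanate-catalysed transesterification under neutral conditions exchanges ethanol for the allylic alcohol without touching the carbinol centre or the Z alkene.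

Step 12
Reactants: 20 (Z)-but-2-en-1-yl (3S)-3-hydroxybutanoate
Product: 22 (2S,3S)-2-[(2R)-but-3-en-2-yl]-3-hydroxybutanoic acid, via dilithium alkoxide enolate 21 (not isolated)
Conditions: LiN(iPr)2 (2.3 equiv), THF, −78 → 23 °C, then 50 °C; aqueous HCl
Reagents that add atoms: none
Why: Ireland–Claisen rearrangement of the β-hydroxy ester dianion, a reaction known for crotyl 3-hydroxybutanoates, in which the lithium chelate holds the enolate oxygen cis to C3 and shields the face bearing the carbinol methyl so that C2 is formed anti to it (the sense of Fráter–Seebach alkylation), while the chair transition state with the Z-methyl axial sets the butenyl centre as R.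

Step 13
Reactants: 22 (2S,3S)-2-[(2R)-but-3-en-2-yl]-3-hydroxybutanoic acid
Product: 23 (2S,3S)-2-[(2R)-but-3-en-2-yl]-3-hydroxy-N-methoxy-N-methylbutanamide
Conditions: MeNH(OMe)·HCl, EDC·HCl, HOBt (cat.), iPr2NEt, CH2Cl2, 0 → 23 °C
Reagents that add atoms: N,O-dimethylhydroxylamine hydrochloride, CNOC.Cl
Why: Carbodiimide-mediated amide coupling gives the Weinreb amide without affecting any stereocentre.

Step 14
Reactants: 23 (2S,3S)-2-[(2R)-but-3-en-2-yl]-3-hydroxy-N-methoxy-N-methylbutanamide
Product: 24 (2S,3S)-2-[(2R)-but-3-en-2-yl]-3-[(tert-butyldimethylsilyl)oxy]-N-methoxy-N-methylbutanamide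
Conditions: TBSCl, imidazole, DMF, 23 °C
Reagents that add atoms: tert-butyldimethylsilyl chloride, CC(C)(C)[Si](C)(C)Cl
Why: Silyl ether formation protects the secondary alcohol against the Grignard reagent and the amide base used later.

Step 15
Reactants: 24 (2S,3S)-2-[(2R)-but-3-en-2-yl]-3-[(tert-butyldimethylsilyl)oxy]-N-methoxy-N-methylbutanamide; 25 allylmagnesium bromide
Product: 26 (5S,6R)-5-[(1S)-1-[(tert-butyldimethylsilyl)oxy]ethyl]-6-methylocta-1,7-dien-4-one
Conditions: THF, −78 °C; cold aqueous NH4Cl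
Reagents that add atoms: none
Why: Weinreb ketone synthesis, in which the magnesium chelate of the tetrahedral adduct survives until the cold quench, so the β,γ-unsaturated ketone should form without over-addition, conjugation or α-epimerisation.

Step 16
Reactants: 26 (5S,6R)-5-[(1S)-1-[(tert-butyldimethylsilyl)oxy]ethyl]-6-methylocta-1,7-dien-4-one
Product: 27 (5R,6S)-6-[(1S)-1-[(tert-butyldimethylsilyl)oxy]ethyl]-5-methylcyclohex-3-en-1-one
Conditions: second-generation Grubbs catalyst RuCl2(=CHPh)(PCy3)(H2IMes) (3 mol %), CH2Cl2 (5 mM), 40 °C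
Reagents that add atoms: none
Why: Ring-closing metathesis of the two terminal alkenes closes the six-membered ring C with loss of ethylene.

Step 17
Reactants: 27 (5R,6S)-6-[(1S)-1-[(tert-butyldimethylsilyl)oxy]ethyl]-5-methylcyclohex-3-en-1-one
Product: 28 (2S,3R)-2-[(1S)-1-[(tert-butyldimethylsilyl)oxy]ethyl]-3-methylcyclohexan-1-one
Conditions: H2 (1 atm), Pt/C (5 wt %), EtOAc, 23 °C
Reagents that add atoms: none
Why: Heterogeneous hydrogenation on platinum, chosen for its low tendency to alkene migration, saturates the cis-disubstituted ring alkene without disturbing the adjacent methyl-bearing centre or the α-centre, which leaves the methyl group and the side chain cis.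

Step 18
Reactants: 28 (2S,3R)-2-[(1S)-1-[(tert-butyldimethylsilyl)oxy]ethyl]-3-methylcyclohexan-1-one
Product: 30 (5R,6S)-6-[(1S)-1-[(tert-butyldimethylsilyl)oxy]ethyl]-5-methylcyclohex-1-en-1-yl trifluoromethanesulfonate, via lithium enolate 29 (not isolated)
Conditions: LiN(iPr)2, THF, −78 °C; then PhNTf2, −78 → 0 °C
Reagents that add atoms: N-phenylbis(trifluoromethanesulfonimide), O=S(=O)(N(c1ccccc1)S(=O)(=O)C(F)(F)F)C(F)(F)F
Why: Kinetic deprotonation at −78 °C removes a proton from the unsubstituted α-methylene and not from the hindered α-methine, and O-sulfonylation of this enolate gives the less substituted enol triflate with the stereocentres intact.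

Step 19
Reactants: 17 7-[(tert-butyldimethylsilyl)oxy]-5-methoxy-3,4-dimethyl-6-(3-methylbut-2-en-1-yl)-2-oxo-2H-chromene-8-carbaldehyde; 30 (5R,6S)-6-[(1S)-1-[(tert-butyldimethylsilyl)oxy]ethyl]-5-methylcyclohex-1-en-1-yl trifluoromethanesulfonate
Product: 31 7-[(tert-butyldimethylsilyl)oxy]-8-[{(5R,6R)-6-[(1S)-1-[(tert-butyldimethylsilyl)oxy]ethyl]-5-methylcyclohex-1-en-1-yl}(hydroxy)methyl]-5-methoxy-3,4-dimethyl-6-(3-methylbut-2-en-1-yl)-2H-chromen-2-one (both epimers at the new carbinol carbon)
Conditions: CrCl2 (6 equiv), NiCl2 (2 mol %), DMF, 23 °C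
Reagents that add atoms: none
Why: Nozaki–Hiyama–Kishi coupling, in which zerovalent nickel inserts into the alkenyl triflate and transmetalation to trivalent chromium gives an alkenylchromium species that adds to the aldehyde but not to the lactone or the silyl ethers.

Step 20
Reactants: 31 the carbinol mixture from step 19
Product: 32 7-[(tert-butyldimethylsilyl)oxy]-8-{(5R,6R)-6-[(1S)-1-[(tert-butyldimethylsilyl)oxy]ethyl]-5-methylcyclohex-1-ene-1-carbonyl}-5-methoxy-3,4-dimethyl-6-(3-methylbut-2-en-1-yl)-2H-chromen-2-one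
Conditions: Dess–Martin periodinane, CH2Cl2, 0 → 23 °C
Reagents that add atoms: none
Why: Dess–Martin oxidation converts the benzylic and allylic secondary alcohol into the aryl alkenyl ketone under conditions that leave the prenyl alkene and the silyl ethers alone, and both epimers converge on one ketone.

Step 21
Reactants: 32 the bis-silyl ketone from step 20
Product: 33 7-hydroxy-8-{(5R,6R)-6-[(1S)-1-hydroxyethyl]-5-methylcyclohex-1-ene-1-carbonyl}-5-methoxy-3,4-dimethyl-6-(3-methylbut-2-en-1-yl)-2H-chromen-2-one (target)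
Conditions: HF·pyridine, pyridine, THF, 0 → 23 °C
Reagents that add atoms: none
Why: Fluoride-mediated desilylation removes both silyl ethers under buffered, weakly acidic conditions that should avoid phenoxide-triggered oxa-Michael closure onto the enone and acid-induced cyclisation of the prenyl group.

Compound list
1 | 2',4'-dihydroxy-6'-methoxyacetophenone | COc1cc(O)cc(O)c1C(C)=O | starting material
2 | benzyl bromide | BrCc1ccccc1 | starting material
3 | 4'-(benzyloxy)-2'-hydroxy-6'-methoxyacetophenone | COc1cc(OCc2ccccc2)cc(O)c1C(C)=O | intermediate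
4 | 2-bromopropanoyl bromide (racemic) | CC(Br)C(=O)Br | starting material
5 | 2-acetyl-5-(benzyloxy)-3-methoxyphenyl 2-bromopropanoate (racemic) | COc1cc(OCc2ccccc2)cc(OC(=O)C(C)Br)c1C(C)=O | intermediate
6 | triphenylphosphine | c1ccc(cc1)P(c1ccccc1)c1ccccc1 | starting material
7 | {1-[2-acetyl-5-(benzyloxy)-3-methoxyphenoxy]-1-oxopropan-2-yl}triphenylphosphonium bromide (racemic) | COc1cc(OCc2ccccc2)cc(OC(=O)C(C)[P+](c2ccccc2)(c2ccccc2)c2ccccc2)c1C(C)=O.[Br-] | intermediate (not isolated)
8 | 2-acetyl-5-(benzyloxy)-3-methoxyphenyl 2-(triphenylphosphoranylidene)propanoate | COc1cc(OCc2ccccc2)cc(OC(=O)C(C)=P(c2ccccc2)(c2ccccc2)c2ccccc2)c1C(C)=O | intermediate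
9 | 7-(benzyloxy)-5-methoxy-3,4-dimethylchromen-2-one | COc1cc(OCc2ccccc2)cc2oc(=O)c(C)c(C)c12 | intermediate
10 | 7-hydroxy-5-methoxy-3,4-dimethylchromen-2-one | COc1cc(O)cc2oc(=O)c(C)c(C)c12 | intermediate
11 | hexamethylenetetramine | C1N2CN3CN1CN(C2)C3 | starting material
12 | 7-hydroxy-5-methoxy-3,4-dimethyl-2-oxo-2H-chromene-8-carbaldehyde | COc1cc(O)c(C=O)c2oc(=O)c(C)c(C)c12 | intermediate
13 | 3-chloro-3-methylbut-1-yne | CC(C)(Cl)C#C | starting material
14 | 5-methoxy-3,4-dimethyl-7-[(2-methylbut-3-yn-2-yl)oxy]-2-oxo-2H-chromene-8-carbaldehyde | COc1cc(OC(C)(C)C#C)c(C=O)c2oc(=O)c(C)c(C)c12 | intermediate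
15 | 5-methoxy-3,4-dimethyl-7-[(2-methylbut-3-en-2-yl)oxy]-2-oxo-2H-chromene-8-carbaldehyde | COc1cc(OC(C)(C)C=C)c(C=O)c2oc(=O)c(C)c(C)c12 | intermediate
16 | 7-hydroxy-5-methoxy-3,4-dimethyl-6-(3-methylbut-2-en-1-yl)-2-oxo-2H-chromene-8-carbaldehyde | COc1c(CC=C(C)C)c(O)c(C=O)c2oc(=O)c(C)c(C)c12 | intermediate
17 | 7-[(tert-butyldimethylsilyl)oxy]-5-methoxy-3,4-dimethyl-6-(3-methylbut-2-en-1-yl)-2-oxo-2H-chromene-8-carbaldehyde | COc1c(CC=C(C)C)c(O[Si](C)(C)C(C)(C)C)c(C=O)c2oc(=O)c(C)c(C)c12 | intermediate
18 | ethyl (3S)-3-hydroxybutanoate | CCOC(=O)C[C@H](C)O | starting material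
19 | (Z)-but-2-en-1-ol | C/C=C\CO | starting material
20 | (Z)-but-2-en-1-yl (3S)-3-hydroxybutanoate | C/C=C\COC(=O)C[C@H](C)O | intermediate
21 | dilithium alkoxide enolate of 20 (enolate oxygen cis to C3, chelated by lithium; carbinol S) | [Li+].[Li+].C/C=C\CO/C([O-])=C/[C@H](C)[O-] | intermediate (not isolated)
22 | (2S,3S)-2-[(2R)-but-3-en-2-yl]-3-hydroxybutanoic acid | C=C[C@@H](C)[C@H](C(=O)O)[C@H](C)O | intermediate
23 | (2S,3S)-2-[(2R)-but-3-en-2-yl]-3-hydroxy-N-methoxy-N-methylbutanamide | C=C[C@@H](C)[C@H](C(=O)N(C)OC)[C@H](C)O | intermediate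
24 | (2S,3S)-2-[(2R)-but-3-en-2-yl]-3-[(tert-butyldimethylsilyl)oxy]-N-methoxy-N-methylbutanamide | C=C[C@@H](C)[C@H](C(=O)N(C)OC)[C@H](C)O[Si](C)(C)C(C)(C)C | intermediate
25 | allylmagnesium bromide | C=CC[Mg]Br | starting material
26 | (5S,6R)-5-[(1S)-1-[(tert-butyldimethylsilyl)oxy]ethyl]-6-methylocta-1,7-dien-4-one | C=C[C@@H](C)[C@H](C(=O)CC=C)[C@H](C)O[Si](C)(C)C(C)(C)C | intermediate
27 | (5R,6S)-6-[(1S)-1-[(tert-butyldimethylsilyl)oxy]ethyl]-5-methylcyclohex-3-en-1-one | O=C1CC=C[C@@H](C)[C@H]1[C@H](C)O[Si](C)(C)C(C)(C)C | intermediate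
28 | (2S,3R)-2-[(1S)-1-[(tert-butyldimethylsilyl)oxy]ethyl]-3-methylcyclohexan-1-one (methyl and side chain cis) | O=C1CCC[C@@H](C)[C@H]1[C@H](C)O[Si](C)(C)C(C)(C)C | intermediate
29 | lithium enolate of 28 toward the unsubstituted α-carbon | [Li+].[O-]C1=CCC[C@@H](C)[C@H]1[C@H](C)O[Si](C)(C)C(C)(C)C | intermediate (not isolated)
30 | (5R,6S)-6-[(1S)-1-[(tert-butyldimethylsilyl)oxy]ethyl]-5-methylcyclohex-1-en-1-yl trifluoromethanesulfonate | O=S(=O)(OC1=CCC[C@@H](C)[C@H]1[C@H](C)O[Si](C)(C)C(C)(C)C)C(F)(F)F | intermediate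
31 | 7-[(tert-butyldimethylsilyl)oxy]-8-[{(5R,6R)-6-[(1S)-1-[(tert-butyldimethylsilyl)oxy]ethyl]-5-methylcyclohex-1-en-1-yl}(hydroxy)methyl]-5-methoxy-3,4-dimethyl-6-(3-methylbut-2-en-1-yl)-2H-chromen-2-one (both carbinol epimers) | COc1c(CC=C(C)C)c(O[Si](C)(C)C(C)(C)C)c(C(O)C2=CCC[C@@H](C)[C@H]2[C@H](C)O[Si](C)(C)C(C)(C)C)c2oc(=O)c(C)c(C)c12 | intermediate
32 | 7-[(tert-butyldimethylsilyl)oxy]-8-{(5R,6R)-6-[(1S)-1-[(tert-butyldimethylsilyl)oxy]ethyl]-5-methylcyclohex-1-ene-1-carbonyl}-5-methoxy-3,4-dimethyl-6-(3-methylbut-2-en-1-yl)-2H-chromen-2-one | COc1c(CC=C(C)C)c(O[Si](C)(C)C(C)(C)C)c(C(=O)C2=CCC[C@@H](C)[C@H]2[C@H](C)O[Si](C)(C)C(C)(C)C)c2oc(=O)c(C)c(C)c12 | intermediate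
33 | 7-hydroxy-8-{(5R,6R)-6-[(1S)-1-hydroxyethyl]-5-methylcyclohex-1-ene-1-carbonyl}-5-methoxy-3,4-dimethyl-6-(3-methylbut-2-en-1-yl)-2H-chromen-2-one | COc1c(CC=C(C)C)c(O)c(C(=O)C2=CCC[C@@H](C)[C@H]2[C@H](C)O)c2oc(=O)c(C)c(C)c12 | target

Total step count: 21. Longest linear sequence: 13 steps (steps 1–10 and 19–21); the branch to triflate 30 (steps 11–18) has 8 steps and joins at step 19.

Steps most likely to fail

Step 4. The α-methyl ester ylide may add too slowly to the twisted, di-ortho-substituted acetyl carbonyl, which leaves time for cleavage of the aryl ester. The fallback forms the same C3–C4 bond by an aldol-type closure. It sets out from bromo ester 5: a reductive intramolecular Reformatsky reaction (activated Zn, THF, reflux, or SmI2 at −78 °C) should give 7-(benzyloxy)-4-hydroxy-5-methoxy-3,4-dimethyl-3,4-dihydrochromen-2-one F1 as a diastereomer mixture. Acid-catalysed dehydration of this tertiary benzylic alcohol (TsOH, PhMe, 80 °C) then leads back to coumarin 9.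

Step 12. At the temperature that the non-silylated dianion needs, a boat-like transition state may compete and erode stereocontrol at the methyl-bearing carbon. The fallback replaces reliance on the chair preference of a primary crotyl ester by chirality transfer from a stereogenic allylic carbinol. It sets out from 18 and returns at 27.
- Commercial (R)-but-3-yn-2-ol is C-methylated (n-BuLi, 2 equiv, then MeI) to (2R)-pent-3-yn-2-ol F2.
- Semihydrogenation (H2, Pd/CaCO3 poisoned with Pb(OAc)2) gives (2R,3Z)-pent-3-en-2-ol F3.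
- Transesterification with 18 (Ti(OEt)4) gives (2R,3Z)-pent-3-en-2-yl (3S)-3-hydroxybutanoate F4.
- In the dianionic rearrangement of F4 the carbinol methyl must sit equatorial in the chair, since the alternative places it 1,3-diaxial to the Z-methyl. This should give (2S,3S)-3-hydroxy-2-[(2R,3E)-pent-3-en-2-yl]butanoic acid F5.
- The conditions of steps 13–15 then give Weinreb amide (2S,3S)-3-hydroxy-N-methoxy-N-methyl-2-[(2R,3E)-pent-3-en-2-yl]butanamide F6, its silyl ether (2S,3S)-3-[(tert-butyldimethylsilyl)oxy]-N-methoxy-N-methyl-2-[(2R,3E)-pent-3-en-2-yl]butanamide F7 and the allyl ketone (5S,6R,7E)-5-[(1S)-1-[(tert-butyldimethylsilyl)oxy]ethyl]-6-methylnona-1,7-dien-4-one F8.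
- Ring-closing metathesis of F8 under the conditions of step 16 expels propene and gives cyclohexenone 27.

Step 19. The alkenylchromium species may add too slowly to the aldehyde, which is flanked by the silyloxy group at C7 and by O1, so that the α-branched alkenyl triflate is consumed by protodemetalation instead. The fallback replaces the in situ nickel/chromium coupling by a preformed, far more nucleophilic alkenylmetal. It sets out from triflate 30: stannylation (Me3SnSnMe3, Pd(PPh3)4, LiCl, THF, 60 °C) should give [(5R,6S)-6-[(1S)-1-[(tert-butyldimethylsilyl)oxy]ethyl]-5-methylcyclohex-1-en-1-yl]trimethylstannane F9. Tin–lithium exchange (MeLi, THF, −78 °C), transmetalation with CeCl3 and addition to aldehyde 17 at −78 °C follow, with an acetic acid quench at that temperature to prevent silyl migration from the phenol oxygen. This leads back to carbinol 31.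

Further compounds
F1 | step 4 | 7-(benzyloxy)-4-hydroxy-5-methoxy-3,4-dimethyl-3,4-dihydrochromen-2-one (diastereomer mixture, racemic) | COc1cc(OCc2ccccc2)cc2OC(=O)C(C)C(C)(O)c12
F2 | step 12 | (2R)-pent-3-yn-2-ol | CC#C[C@@H](C)O
F3 | step 12 | (2R,3Z)-pent-3-en-2-ol | C/C=C\[C@@H](C)O
F4 | step 12 | (2R,3Z)-pent-3-en-2-yl (3S)-3-hydroxybutanoate | C/C=C\[C@@H](C)OC(=O)C[C@H](C)O
F5 | step 12 | (2S,3S)-3-hydroxy-2-[(2R,3E)-pent-3-en-2-yl]butanoic acid | C/C=C/[C@@H](C)[C@H](C(=O)O)[C@H](C)O
F6 | step 12 | (2S,3S)-3-hydroxy-N-methoxy-N-methyl-2-[(2R,3E)-pent-3-en-2-yl]butanamide | C/C=C/[C@@H](C)[C@H](C(=O)N(C)OC)[C@H](C)O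
F7 | step 12 | (2S,3S)-3-[(tert-butyldimethylsilyl)oxy]-N-methoxy-N-methyl-2-[(2R,3E)-pent-3-en-2-yl]butanamide | C/C=C/[C@@H](C)[C@H](C(=O)N(C)OC)[C@H](C)O[Si](C)(C)C(C)(C)C
F8 | step 12 | (5S,6R,7E)-5-[(1S)-1-[(tert-butyldimethylsilyl)oxy]ethyl]-6-methylnona-1,7-dien-4-one | C/C=C/[C@@H](C)[C@H](C(=O)CC=C)[C@H](C)O[Si](C)(C)C(C)(C)C
F9 | step 19 | [(5R,6S)-6-[(1S)-1-[(tert-butyldimethylsilyl)oxy]ethyl]-5-methylcyclohex-1-en-1-yl]trimethylstannane | C[Sn](C)(C)C1=CCC[C@@H](C)[C@H]1[C@H](C)O[Si](C)(C)C(C)(C)C
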